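The numbering follows p-menthane: C1 carries C7H2O, C2 is the ketone, C3 bears OH, C4 bears isopropyl, C5 bears the ring tiglate and C6 is =CH. The cyclohexenone ring is cut at C2–C3 and C4–C5. Its anti 1,3-dioxygenation at C3 and C5 around C4, with C2 placed 1,4 to O–C5 across C1=C6, is the retron of an inverse-demand Diels–Alder reaction. The partners are methyl 2-pyrone-3-carboxylate and the (E)-silyl enol ether of isovaleraldehyde. One catalytic asymmetric cycloaddition forms both bonds and all three stereocentres. The pyrone oxygen becomes O–C5 and the enol oxygen becomes O–C3. C2 reacts with reversed polarity as a malonate carbon and is unmasked later by anodic double decarboxylation.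

Key step: step 3

Assumption: the Yb(OTf)3/(R)-BINOL complex is taken to leave open the pyrone face that leads to the enantiomer drawn; if the sense of induction is the opposite, (S)-BINOL is used with no other change.

Step 1
Reactants: 1 (E)-but-2-enal (crotonaldehyde)
Product: 2 (E)-trimethyl[(3-methylbut-1-en-1-yl)oxy]silane
Conditions: MeMgBr (1.2 equiv), CuBr·SMe2 (5 mol %), TMSCl (2 equiv), HMPA (2 equiv), THF, −78 °C; Et3N, pentane, cold aq NaHCO3
Reagents that add atoms: methylmagnesium bromide, C[Mg]Br; chlorotrimethylsilane, C[Si](C)(C)Cl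
Why: Chlorosilane-accelerated, copper-catalysed conjugate addition of the Grignard reagent to the s-trans enal builds the isopropyl group and silylates the enolate as it forms, which should fix the E geometry of the enol ether.

Step 2
Reactants: 2 (E)-trimethyl[(3-methylbut-1-en-1-yl)oxy]silane
Product: 4 (E)-tert-butyldimethyl[(3-methylbut-1-en-1-yl)oxy]silane, via lithium enolate 3 (not isolated)
Conditions: MeLi (1.05 equiv), THF, 0 °C; TBSCl (1.2 equiv), HMPA, −78 °C → rt
Reagents that add atoms: tert-butyldimethylsilyl chloride, CC(C)(C)[Si](C)(C)Cl; methyllithium, [Li]C (lithium of 3 only)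
Why: Cleavage of the Si–O bond by methyllithium regenerates the enolate with retention of its geometry, and O-silylation in the presence of HMPA exchanges the labile TMS group for a TBS group that survives to the last step.

Step 3
Reactants: 4 (E)-tert-butyldimethyl[(3-methylbut-1-en-1-yl)oxy]silane; 5 methyl 2-oxo-2H-pyran-3-carboxylate
Product: 6 methyl (1S,4R,7S,8R)-8-[(tert-butyldimethylsilyl)oxy]-7-isopropyl-3-oxo-2-oxabicyclo[2.2.2]oct-5-ene-4-carboxylate (OTBS endo, syn to the alkene bridge; isopropyl exo, syn to the lactone bridge)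
Conditions: Yb(OTf)3 (20 mol %), (R)-BINOL (24 mol %), iPr2NEt (48 mol %), 4 Å MS, CH2Cl2, 0 °C → rt, 4 (3 equiv)
Reagents that add atoms: none
Why: The ytterbium BINOL complex binds the lactone and ester carbonyl groups of 5 as a chelate and lowers its LUMO, so that the electron-rich alkene of 4 adds across pyrone C6 and C3 in a concerted, asynchronous inverse-electron-demand Diels–Alder reaction, the reaction type established for 5 and vinyl ethers under chiral lanthanide or titanium BINOL catalysis. The six-membered carbocycle closes by suprafacial [4+2] cycloaddition on one face of the planar pyrone, whose O1–C2 lactone unit becomes the two-atom bridge of a 2-oxabicyclo[2.2.2]octene. Regiochemistry follows the polarisation of both partners: the nucleophilic, isopropyl-bearing carbon of 4 bonds to electrophilic pyrone C6 next to the ring oxygen, and the oxygen-bearing carbon bonds to the malonate-type pyrone C3, which unites two carbons that are both electrophilic in the target. The E geometry of 4 is transferred as the trans relation of OTBS and isopropyl, and the endo preference of the silyloxy group places it anti and the isopropyl group syn to the lactone bridge, so that target C3, C4 and C5 arise in the correct relative sense in one event, while the ester-bearing bridgehead centre is tied to them by the bridge and is erased in step 4. The absolute sense comes from the BINOL ligand, which shields one face of the chelated pyrone. The step needs cycloaddition to outrun Mukaiyama–Michael addition with silyl transfer and thermal loss of CO2, which the robust TBS group, the mild lanthanide Lewis acid and a temperature at or below room temperature should secure.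

Step 4
Reactants: 6 methyl (1S,4R,7S,8R)-8-[(tert-butyldimethylsilyl)oxy]-7-isopropyl-3-oxo-2-oxabicyclo[2.2.2]oct-5-ene-4-carboxylate
Product: 7 (4S,5S,6R)-6-[(tert-butyldimethylsilyl)oxy]-4-hydroxy-5-isopropylcyclohex-2-ene-1,1-dicarboxylic acid
Conditions: LiOH·H2O (8 equiv), THF/MeOH/H2O, 0 → 45 °C; cold 1 M HCl to pH 3, EtOAc
Reagents that add atoms: lithium hydroxide, [Li+].[OH-]; water, O
Why: Saponification opens the allylic lactone bridge and then cleaves the methyl ester, which frees O–C5 as the alcohol and leaves the three stereocentres untouched, because the quaternary malonate carbon cannot enolise and the hindered TBS ether resists aqueous base.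

Step 5
Reactants: 7 (4S,5S,6R)-6-[(tert-butyldimethylsilyl)oxy]-4-hydroxy-5-isopropylcyclohex-2-ene-1,1-dicarboxylic acid
Product: 9 (4S,5S,6R)-6-[(tert-butyldimethylsilyl)oxy]-4-hydroxy-5-isopropylcyclohex-2-en-1-one, via dimethyl ketal 8 (not isolated)
Conditions: NH3 (7 M in MeOH, 4 equiv), MeOH, graphite anode and cathode, undivided cell, constant current, about 5 F/mol, rt; then 1 M HCl, THF, 0 °C
Reagents that add atoms: methanol, CO (into intermediate 8); water, O
Why: Hofer–Moest (non-Kolbe) anodic oxidation removes both carboxylates of the disubstituted malonic acid as CO2 through cations at C2 that methanol traps, the second one stabilised by the first methoxy group, and mild acid then releases the conjugated ketone, a path that never places a carbanion next to the β-silyloxy group, so that nothing is eliminated or epimerised.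

Step 6
Reactants: 9 (4S,5S,6R)-6-[(tert-butyldimethylsilyl)oxy]-4-hydroxy-5-isopropylcyclohex-2-en-1-one
Product: 10 (4S,5S,6R)-6-[(tert-butyldimethylsilyl)oxy]-4-hydroxy-2-(hydroxymethyl)-5-isopropylcyclohex-2-en-1-one
Conditions: 37 % aq HCHO (5 equiv), DMAP (0.3 equiv), THF, rt
Reagents that add atoms: formaldehyde, C=O
Why: In the Morita–Baylis–Hillman reaction DMAP adds reversibly to C6, the enolate attacks formaldehyde through C1 and loss of DMAP restores the enone, so that C7 enters without strong base while C3 already holds its more stable equatorial, trans configuration.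

Step 7
Reactants: 10 (4S,5S,6R)-6-[(tert-butyldimethylsilyl)oxy]-4-hydroxy-2-(hydroxymethyl)-5-isopropylcyclohex-2-en-1-one; 11 (E)-2-methylbut-2-enoyl chloride (tigloyl chloride)
Product: 12 [(3S,4S,5R)-5-[(tert-butyldimethylsilyl)oxy]-4-isopropyl-6-oxo-3-{[(E)-2-methylbut-2-enoyl]oxy}cyclohex-1-en-1-yl]methyl (E)-2-methylbut-2-enoate
Conditions: 11 (3 equiv), pyridine (6 equiv), DMAP (5 mol %), CH2Cl2, 0 °C → rt
Reagents that add atoms: tigloyl chloride (11), C/C=C(\C)C(=O)Cl
Why: Acylation of the only two free hydroxy groups installs both tiglates at once, and pyridine in place of a trialkylamine, with little DMAP, should avoid vinylketene formation with deconjugation and SN2' attack on the new allylic ester.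

Step 8
Reactants: 12 [(3S,4S,5R)-5-[(tert-butyldimethylsilyl)oxy]-4-isopropyl-6-oxo-3-{[(E)-2-methylbut-2-enoyl]oxy}cyclohex-1-en-1-yl]methyl (E)-2-methylbut-2-enoate
Product: 13 [(3S,4R,5R)-5-hydroxy-4-isopropyl-6-oxo-3-{[(E)-2-methylbut-2-enoyl]oxy}cyclohex-1-en-1-yl]methyl (E)-2-methylbut-2-enoate (CNP0326914.1)
Conditions: HF·pyridine, pyridine, THF, 0 °C → rt
Reagents that add atoms: none
Why: Fluoride-driven desilylation in a buffered, weakly acidic medium frees the C3 hydroxy group without touching the enone or the two allylic tiglates, and the 1,3-trans relation of O–C3 and O–C5 rules out acyl migration.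

Compound list
1 | (E)-but-2-enal | C/C=C/C=O | starting material
2 | (E)-trimethyl[(3-methylbut-1-en-1-yl)oxy]silane | CC(C)/C=C/O[Si](C)(C)C | intermediate
3 | lithium (E)-3-methylbut-1-en-1-olate | CC(C)/C=C/[O-].[Li+] | intermediate
4 | (E)-tert-butyldimethyl[(3-methylbut-1-en-1-yl)oxy]silane | CC(C)/C=C/O[Si](C)(C)C(C)(C)C | intermediate
5 | methyl 2-oxo-2H-pyran-3-carboxylate | COC(=O)C1=CC=COC1=O | starting material
6 | methyl (1S,4R,7S,8R)-8-[(tert-butyldimethylsilyl)oxy]-7-isopropyl-3-oxo-2-oxabicyclo[2.2.2]oct-5-ene-4-carboxylate | C1=C[C@H](OC2=O)[C@H](C(C)C)[C@@H](O[Si](C)(C)C(C)(C)C)[C@@]12C(=O)OC | intermediate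
7 | (4S,5S,6R)-6-[(tert-butyldimethylsilyl)oxy]-4-hydroxy-5-isopropylcyclohex-2-ene-1,1-dicarboxylic acid | C1=C[C@H](O)[C@H](C(C)C)[C@@H](O[Si](C)(C)C(C)(C)C)C1(C(=O)O)C(=O)O | intermediate
8 | (1S,5R,6S)-5-[(tert-butyldimethylsilyl)oxy]-6-isopropyl-4,4-dimethoxycyclohex-2-en-1-ol | C1=C[C@H](O)[C@H](C(C)C)[C@@H](O[Si](C)(C)C(C)(C)C)C1(OC)OC | intermediate
9 | (4S,5S,6R)-6-[(tert-butyldimethylsilyl)oxy]-4-hydroxy-5-isopropylcyclohex-2-en-1-one | C1=C[C@H](O)[C@H](C(C)C)[C@@H](O[Si](C)(C)C(C)(C)C)C1=O | intermediate
10 | (4S,5S,6R)-6-[(tert-butyldimethylsilyl)oxy]-4-hydroxy-2-(hydroxymethyl)-5-isopropylcyclohex-2-en-1-one | OCC1=C[C@H](O)[C@H](C(C)C)[C@@H](O[Si](C)(C)C(C)(C)C)C1=O | intermediate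
11 | (E)-2-methylbut-2-enoyl chloride | C/C=C(\C)C(=O)Cl | starting material
12 | [(3S,4S,5R)-5-[(tert-butyldimethylsilyl)oxy]-4-isopropyl-6-oxo-3-{[(E)-2-methylbut-2-enoyl]oxy}cyclohex-1-en-1-yl]methyl (E)-2-methylbut-2-enoate | C/C=C(\C)C(=O)OCC1=C[C@H](OC(=O)/C(C)=C/C)[C@H](C(C)C)[C@@H](O[Si](C)(C)C(C)(C)C)C1=O | intermediate
13 | [(3S,4R,5R)-5-hydroxy-4-isopropyl-6-oxo-3-{[(E)-2-methylbut-2-enoyl]oxy}cyclohex-1-en-1-yl]methyl (E)-2-methylbut-2-enoate | C/C=C(\C)C(=O)OCC1=C[C@H](OC(=O)/C(C)=C/C)[C@H](C(C)C)[C@@H](O)C1=O | target

Total step count: 8. Longest linear sequence: 8 steps (1 → 13).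

Steps most likely to fail

1. Step 3. The β-branched, bulky enol ether may add too slowly. It may also add stepwise, so that bond rotation and silyl transfer erode the trans relation, or the catalyst may discriminate the two pyrone faces poorly. The fallback sets out from 4 and comes back at 7. It moves facial control from the catalyst to a covalent auxiliary and activation from a Lewis acid to pressure. Commercial 2-oxo-2H-pyran-3-carboxylic acid is esterified with pantolactone (the enantiomer chosen for the required pyrone face; DCC, DMAP, CH2Cl2) to the pantolactonyl pyrone ester F1. This ester is combined with 4 at about 12 kbar (CH2Cl2, rt) to give the auxiliary-bearing bicyclic lactone F2. The diastereomers can be separated by crystallisation or chromatography. The LiOH treatment of step 4 then cleaves bridge and auxiliary together to give 7.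

2. Step 5. After the first decarboxylation the cation is allylic, so methanol may enter at C6 with transposition of the double bond. The free allylic alcohol may also be oxidised at the anode. The fallback sets out from 6 and comes back at 9. It removes the two carboxyl carbons one at a time while the bridge still holds C2 as a bridgehead, where allylic delocalisation is impossible.
   - SN2 demethylation (LiSPr, HMPA, rt) gives the bridgehead carboxylic acid F3.
   - 2-Mercaptopyridine N-oxide and EDC give the thiohydroxamate ester F4.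
   - Barton decarboxylation under O2 (tBuSH, visible light, toluene, 0 °C) gives the bridgehead hydroperoxide F5.
   - P(OMe)3 reduces it to the α-hydroxy lactone F6.
   - LiOH opens the bridge to the α-hydroxy acid F7, and Pb(OAc)4 (CH2Cl2, 0 °C) converts it by oxidative decarboxylation into 9.

3. Step 6. Addition of DMAP to C6 next to the substituted C5 may be slow, and the base may instead isomerise the γ-hydroxy enone to the 1,4-diketone. The fallback sets out from 9 and comes back at 10, and it brings in C7 by cross-coupling. α-Iodination (I2, pyridine, CH2Cl2, rt) gives the 2-iodo enone F8. Stille coupling with Bu3SnCH2OH (Pd(PPh3)4, CuI, DMF, 50 °C) then gives 10.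

Further compounds
F1 | step 3 | 4,4-dimethyl-2-oxooxolan-3-yl 2-oxo-2H-pyran-3-carboxylate (pantolactone stereochemistry not shown here or in F2) | O=C1OC=CC=C1C(=O)OC1C(=O)OCC1(C)C
F2 | step 3 | 4,4-dimethyl-2-oxooxolan-3-yl ester analogue of 6, same configuration of the bicycle | C1=C[C@H](OC2=O)[C@H](C(C)C)[C@@H](O[Si](C)(C)C(C)(C)C)[C@@]12C(=O)OC1C(=O)OCC1(C)C
F3 | step 5 | 8-[(tert-butyldimethylsilyl)oxy]-7-isopropyl-3-oxo-2-oxabicyclo[2.2.2]oct-5-ene-4-carboxylic acid, configuration as in 6 | C1=C[C@H](OC2=O)[C@H](C(C)C)[C@@H](O[Si](C)(C)C(C)(C)C)[C@@]12C(=O)O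
F4 | step 5 | 2-thioxopyridin-1(2H)-yl ester of F3 | C1=C[C@H](OC2=O)[C@H](C(C)C)[C@@H](O[Si](C)(C)C(C)(C)C)[C@@]12C(=O)ON1C=CC=CC1=S
F5 | step 5 | 8-[(tert-butyldimethylsilyl)oxy]-4-hydroperoxy-7-isopropyl-2-oxabicyclo[2.2.2]oct-5-en-3-one | C1=C[C@H](OC2=O)[C@H](C(C)C)[C@@H](O[Si](C)(C)C(C)(C)C)[C@@]12OO
F6 | step 5 | 8-[(tert-butyldimethylsilyl)oxy]-4-hydroxy-7-isopropyl-2-oxabicyclo[2.2.2]oct-5-en-3-one | C1=C[C@H](OC2=O)[C@H](C(C)C)[C@@H](O[Si](C)(C)C(C)(C)C)[C@@]12O
F7 | step 5 | 6-[(tert-butyldimethylsilyl)oxy]-1,4-dihydroxy-5-isopropylcyclohex-2-ene-1-carboxylic acid, carboxyl cis to the C4 hydroxy group | C1=C[C@H](O)[C@H](C(C)C)[C@@H](O[Si](C)(C)C(C)(C)C)[C@]1(O)C(=O)O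
F8 | step 6 | (4R,5S,6R)-6-[(tert-butyldimethylsilyl)oxy]-4-hydroxy-2-iodo-5-isopropylcyclohex-2-en-1-one | IC1=C[C@H](O)[C@H](C(C)C)[C@@H](O[Si](C)(C)C(C)(C)C)C1=O
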